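**Strategy.** The route rests on disconnecting the cyclobutane bond between C10, the quaternary methyl-bearing carbon, and C4, the ring CH next to the enone β-carbon (longipinane numbering). In the key step a titanocene chloride opens a C9–C10 epoxide of a cis-fused bicyclo[5.4.0]undecane (himachalane-type) epoxy enone; the tertiary C10 radical adds 4-exo to C4, the β-carbon of a carvone-like 2-methylcyclohexenone. One operation closes the four-membered ring of the bicyclo[3.1.1]heptane core, creates the quaternary centre and releases the only free hydroxyl (C9–OH), the feature exploited being the C9 carbinol flanking quaternary C10. The precursor carries both esters and comes from a Diels–Alder/ring-closing-metathesis sequence; a three-step carbonyl transposition finishes the enone.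

Key step: step 13

Numbering: longipinane locants follow the target SMILES after the angelate: C7 (angelate), C8 (methylbutanoate), C9 (OH), C10 (quaternary, CH3), C11, C1 (C=O), C2, C3 (CH3), C4, C5, C6 (gem-dimethyl). Ring A is the six-membered ring C1–C5/C11, ring B the seven-membered ring C5–C11. "4,10-Seco" compounds lack the C4–C10 bond. α is the face of ring B that carries O-8 and O-9 (and H-5, H-11 in the seco compounds); β is the opposite face.

Assumption: allyl methoxymethyl ether 6 is taken as a purchasable reagent; (+)-Ipc2BOMe is taken to deliver the allyl unit to the Re face of aldehyde 5 and the (S)-oxazaborolidinium ion to expose the Si face of the dienophile α-carbon, as their usual models predict, and the mirror-image controller would be used if a sense were opposite here.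

Step 1
Reactants: 1 3-hydroxy-2,2-dimethylpropanal; 2 1-(triphenylphosphoranylidene)propan-2-one
Product: 3 (3E)-6-hydroxy-5,5-dimethylhex-3-en-2-one
Conditions: toluene, 90 °C
Reagents that add atoms: none
Why: A Wittig olefination with the stabilised ylide should give the E-enone and tolerates the free hydroxyl of the hydroxy aldehyde.

Step 2
Reactants: 3 (3E)-6-hydroxy-5,5-dimethylhex-3-en-2-one
Product: 4 (3E)-2,2,5-trimethylhexa-3,5-dien-1-ol
Conditions: Ph3PCH3Br, KOt-Bu (excess), THF, 0 °C → rt
Reagents that add atoms: methyltriphenylphosphonium bromide, C[P+](c1ccccc1)(c1ccccc1)c1ccccc1.[Br-]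
Why: Wittig methylenation attacks the ketone carbonyl of the enone in a 1,2-sense and should give the 2-methyl-1,3-diene with the E bond untouched.

Step 3
Reactants: 4 (3E)-2,2,5-trimethylhexa-3,5-dien-1-ol
Product: 5 (3E)-2,2,5-trimethylhexa-3,5-dienal
Conditions: Dess–Martin periodinane, NaHCO3, CH2Cl2, 0 °C → rt
Reagents that add atoms: none
Why: Dess–Martin oxidation of the neopentyl alcohol gives an aldehyde with a quaternary α-carbon, so neither enolisation nor migration of the double bonds can follow.

Step 4
Reactants: 5 (3E)-2,2,5-trimethylhexa-3,5-dienal; 6 allyl methoxymethyl ether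
Product: 9 (3S,4S,6E)-3-(methoxymethoxy)-5,5,8-trimethylnona-1,6,8-trien-4-ol, via allylborane 7 (not isolated), via borinate 8 (not isolated)
Conditions: 6, sec-BuLi, THF, −78 °C; (+)-Ipc2BOMe; BF3·OEt2; then 5, −78 °C; NaOH, H2O2, 0 °C → rt
Reagents that add atoms: none
Why: Brown alkoxyallylboration through a chair Zimmerman–Traxler transition state: the Z-γ-alkoxyallyl unit gives the syn 1,2-diol pattern and the isopinocampheyl groups derived from (−)-α-pinene steer attack to the Re face of the aldehyde, which sets C7 and C8 as 3S,4S in 9.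

Step 5
Reactants: 9 (3S,4S,6E)-3-(methoxymethoxy)-5,5,8-trimethylnona-1,6,8-trien-4-ol; 10 angelic acid
Product: 12 (3S,4S,6E)-3-(methoxymethoxy)-5,5,8-trimethylnona-1,6,8-trien-4-yl (2Z)-2-methylbut-2-enoate, via mixed anhydride 11 (not isolated)
Conditions: 10, 2,4,6-Cl3C6H2COCl, Et3N, toluene, rt; then 9, DMAP, 70 °C
Reagents that add atoms: none
Why: Yamaguchi esterification acylates the only free, neopentyl hydroxyl through the mixed anhydride under conditions that normally keep the Z geometry of angelates.

Step 6
Reactants: 12 the angelate triene; 13 but-3-en-2-one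
Product: 14 (3S,4S)-5-[(1S,6R)-6-acetyl-3-methylcyclohex-2-en-1-yl]-3-(methoxymethoxy)-5-methylhex-1-en-4-yl (2Z)-2-methylbut-2-enoate (acetyl and side chain cis)
Conditions: (S)-o-tolyl-CBS oxazaborolidine (20 mol%), Tf2NH (16 mol%), CH2Cl2, −78 → −40 °C
Reagents that add atoms: none
Why: Lewis-acid-catalysed Diels–Alder reaction with a chiral oxazaborolidinium ion: the 1-alkyl and 3-methyl groups of the diene both direct the C5–C11 and C2–C1 bonds, the endo transition state places acetyl and side chain cis, and the catalyst selects the Si face of the dienophile α-carbon, so that C5 and C11 are set.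

Step 7
Reactants: 14 the Diels–Alder methyl ketone
Product: 15 (3S,4S)-3-(methoxymethoxy)-5-methyl-5-[(1S,6R)-3-methyl-6-(prop-1-en-2-yl)cyclohex-2-en-1-yl]hex-1-en-4-yl (2Z)-2-methylbut-2-enoate
Conditions: Zn, CH2Br2, TiCl4, THF–CH2Cl2, 0 °C → rt
Reagents that add atoms: dibromomethane, BrCBr
Why: Lombardo–Takai methylenation turns the methyl ketone into the isopropenyl group without base, so the epimerisable C11 centre and the ester are preserved.

Step 8
Reactants: 15 the isopropenyl triene
Product: 16 7β-angeloyloxy-8α-(methoxymethoxy)-4,10-secolongipina-3,9-diene (5αH,11αH, cis-fused)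
Conditions: second-generation Grubbs catalyst (5 mol%), CH2Cl2, 40 °C
Reagents that add atoms: none
Why: Ring-closing metathesis of the vinyl and isopropenyl groups, held cis on ring A, closes the seven-membered ring B and gives the trisubstituted C9=C10 alkene.

Step 9
Reactants: 16 the bicyclic methoxymethyl ether
Product: 17 7β-angeloyloxy-4,10-secolongipina-3,9-dien-8α-ol
Conditions: Me2BBr, CH2Cl2, −78 °C; then aq. NaHCO3
Reagents that add atoms: none
Why: Cleavage of the methoxymethyl acetal with Me2BBr at low temperature frees the allylic C8 hydroxyl and leaves the angelate and both alkenes alone.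

Step 10
Reactants: 17 the allylic alcohol
Product: 18 7β-angeloyloxy-9α,10α-epoxy-4,10-secolongipin-3-en-8α-ol
Conditions: VO(acac)2 (5 mol%), t-BuOOH, CH2Cl2, 0 °C
Reagents that add atoms: tert-butyl hydroperoxide, CC(C)(C)OO
Why: Hydroxyl-directed vanadium-catalysed epoxidation delivers oxygen to C9=C10 on the face of the C8 hydroxyl (cis epoxy alcohol, which sets C9) and spares the undirected ring A alkene and the electron-poor angelate.

Step 11
Reactants: 18 the epoxy alcohol; 19 (2R)-2-methylbutanoic acid
Product: 20 7β-angeloyloxy-9α,10α-epoxy-8α-[(2R)-2-methylbutanoyloxy]-4,10-secolongipin-3-ene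
Conditions: EDC·HCl, DMAP, CH2Cl2, 0 °C → rt
Reagents that add atoms: none
Why: Steglich-type carbodiimide esterification of the only free hydroxyl introduces the C8 ester, whose own stereocentre comes unchanged from the acid.

Step 12
Reactants: 20 the epoxy diester
Product: 21 7β-angeloyloxy-9α,10α-epoxy-8α-[(2R)-2-methylbutanoyloxy]-4,10-secolongipin-3-en-2-one
Conditions: Rh2(cap)4 (dirhodium tetracaprolactamate, 1 mol%), t-BuOOH, K2CO3, CH2Cl2, rt
Reagents that add atoms: tert-butyl hydroperoxide, CC(C)(C)OO
Why: Allylic C–H oxidation with dirhodium caprolactamate and t-BuOOH should occur at C2, the only allylic methylene of the ring A alkene (C5–H is a shielded methine), and give the carvone-type enone.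

Step 13
Reactants: 21 the epoxy enone
Product: 22 7β-angeloyloxy-9α-hydroxy-8α-[(2R)-2-methylbutanoyloxy]longipinan-2-one (mixture of C3 epimers)
Conditions: Cp2TiCl2 (20 mol%), Zn dust, 2,4,6-collidine hydrochloride, THF, rt
Reagents that add atoms: none
Why: Cp2TiCl (trivalent titanium, from Cp2TiCl2 and Zn) transfers one electron to the epoxide, the C10–O bond breaks to give the tertiary C10 radical and the C9 titanium alkoxide, the radical adds to C4, the β-carbon of the enone, and the α-keto radical is reduced to a titanium enolate that collidinium chloride protonates together with the alkoxide, which regenerates the catalyst. The closest known reaction type is the titanocene-mediated reductive epoxide opening (Nugent–RajanBabu reaction) followed by 4-exo-trig radical cyclisation onto α,β-unsaturated carbonyl compounds, as in the ring closure of epoxy carvones to pinane-type cyclobutanes. The cyclobutane C4–C5–C11–C10 closes in the 4-exo-trig mode, and the same bond completes the bicyclo[3.1.1]heptanone, whose six-membered ring C10–C11–C1–C2–C3–C4 is thereby closed 6-endo with respect to the C3=C4 bond. C4 sits on the β face of ring B through C5, so C10 can be reached only from that face and the cis ring fusion from step 6 fixes both new centres C4 and C10, C9 keeps the configuration from step 10, and C3 forms as an epimer mixture that step 14 removes. The step needs homolysis at the more substituted C10–O bond, secured by the stability of the tertiary radical, and ring closure faster than reduction of that radical, which the electron-poor enone, the stabilised product radical and the fully substituted tether favour. The esters, the angelate and the new hydroxyl are inert to the reagent.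

Step 14
Reactants: 22 the tricyclic hydroxy ketone
Product: 23 7β-angeloyloxy-2,9α-dihydroxy-8α-[(2R)-2-methylbutanoyloxy]longipin-2-en-1-one (diosphenol)
Conditions: SeO2, 1,4-dioxane, 80 °C
Reagents that add atoms: selenium dioxide, O=[Se]=O
Why: Riley oxidation of the α-methylene C1 gives the 1,2-dione, which can enolise only toward C3 because C11 is a bridgehead, so that a single diosphenol results and the C3 epimers converge.

Step 15
Reactants: 23 the diosphenol
Product: 24 the 2-O-trifluoromethanesulfonate of 23
Conditions: PhNTf2, Et3N, DMAP (cat.), CH2Cl2, 0 °C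
Reagents that add atoms: N-phenylbis(trifluoromethanesulfonimide), O=S(=O)(N(c1ccccc1)S(=O)(=O)C(F)(F)F)C(F)(F)F
Why: Sulfonylation of the acidic enol hydroxyl (enol triflate formation) should be selective over the hindered, neopentyl C9 alcohol.

Step 16
Reactants: 24 the enol triflate
Product: 25 (4R,5S,7S,8S,9S,10R,11R)-7-angeloyloxy-9-hydroxy-8-[(2R)-2-methylbutanoyloxy]longipin-2-en-1-one (target)
Conditions: Pd(OAc)2 (5 mol%), PPh3, HCO2H, n-Bu3N, DMF, 60 °C
Reagents that add atoms: none
Why: Palladium-catalysed formate reduction of the enol triflate (oxidative addition to zerovalent palladium, hydride transfer, reductive elimination) replaces the C2 oxygen by hydrogen and leaves the verbenone-type enone.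

**Compound list**

1 | 3-hydroxy-2,2-dimethylpropanal | OCC(C)(C)C=O | starting material
2 | 1-(triphenylphosphoranylidene)propan-2-one | CC(=O)C=P(c1ccccc1)(c1ccccc1)c1ccccc1 | starting material
3 | (3E)-6-hydroxy-5,5-dimethylhex-3-en-2-one | CC(=O)/C=C/C(C)(C)CO | intermediate
4 | (3E)-2,2,5-trimethylhexa-3,5-dien-1-ol | CC(=C)/C=C/C(C)(C)CO | intermediate
5 | (3E)-2,2,5-trimethylhexa-3,5-dienal | CC(=C)/C=C/C(C)(C)C=O | intermediate
6 | allyl methoxymethyl ether, 3-(methoxymethoxy)prop-1-ene | C=CCOCOC | starting material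
7 | B-[(2Z)-3-(methoxymethoxy)prop-2-en-1-yl]diisopinocampheylborane, isopinocampheyl groups from (−)-α-pinene | COCO/C=C\CB([C@H]1C[C@H]2C[C@@H]([C@@H]1C)C2(C)C)[C@H]1C[C@H]2C[C@@H]([C@@H]1C)C2(C)C | intermediate
8 | diisopinocampheylborinate ester of 9 | CC(=C)/C=C/C(C)(C)[C@H](OB([C@H]1C[C@H]2C[C@@H]([C@@H]1C)C2(C)C)[C@H]1C[C@H]2C[C@@H]([C@@H]1C)C2(C)C)[C@@H](OCOC)C=C | intermediate
9 | (3S,4S,6E)-3-(methoxymethoxy)-5,5,8-trimethylnona-1,6,8-trien-4-ol | CC(=C)/C=C/C(C)(C)[C@H](O)[C@@H](OCOC)C=C | intermediate
10 | angelic acid, (2Z)-2-methylbut-2-enoic acid | C/C=C(/C)C(=O)O | starting material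
11 | (2Z)-2-methylbut-2-enoic 2,4,6-trichlorobenzoic anhydride | C/C=C(/C)C(=O)OC(=O)c1c(Cl)cc(Cl)cc1Cl | intermediate
12 | (3S,4S,6E)-3-(methoxymethoxy)-5,5,8-trimethylnona-1,6,8-trien-4-yl (2Z)-2-methylbut-2-enoate | C/C=C(/C)C(=O)O[C@H]([C@@H](OCOC)C=C)C(C)(C)/C=C/C(C)=C | intermediate
13 | but-3-en-2-one (methyl vinyl ketone) | CC(=O)C=C | starting material
14 | (3S,4S)-5-[(1S,6R)-6-acetyl-3-methylcyclohex-2-en-1-yl]-3-(methoxymethoxy)-5-methylhex-1-en-4-yl (2Z)-2-methylbut-2-enoate | C/C=C(/C)C(=O)O[C@H]([C@@H](OCOC)C=C)C(C)(C)[C@H]1C=C(C)CC[C@H]1C(C)=O | intermediate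
15 | (3S,4S)-3-(methoxymethoxy)-5-methyl-5-[(1S,6R)-3-methyl-6-(prop-1-en-2-yl)cyclohex-2-en-1-yl]hex-1-en-4-yl (2Z)-2-methylbut-2-enoate | C/C=C(/C)C(=O)O[C@H]([C@@H](OCOC)C=C)C(C)(C)[C@H]1C=C(C)CC[C@H]1C(C)=C | intermediate
16 | 7β-angeloyloxy-8α-(methoxymethoxy)-4,10-secolongipina-3,9-diene (5αH,11αH) | C/C=C(/C)C(=O)O[C@@H]1[C@@H](OCOC)C=C(C)[C@@H]2CCC(C)=C[C@@H]2C1(C)C | intermediate
17 | 7β-angeloyloxy-4,10-secolongipina-3,9-dien-8α-ol | C/C=C(/C)C(=O)O[C@@H]1[C@@H](O)C=C(C)[C@@H]2CCC(C)=C[C@@H]2C1(C)C | intermediate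
18 | 7β-angeloyloxy-9α,10α-epoxy-4,10-secolongipin-3-en-8α-ol | C/C=C(/C)C(=O)O[C@@H]1[C@@H](O)[C@H]3O[C@@]3(C)[C@@H]2CCC(C)=C[C@@H]2C1(C)C | intermediate
19 | (2R)-2-methylbutanoic acid | CC[C@@H](C)C(=O)O | starting material
20 | 7β-angeloyloxy-9α,10α-epoxy-8α-[(2R)-2-methylbutanoyloxy]-4,10-secolongipin-3-ene | C/C=C(/C)C(=O)O[C@@H]1[C@@H](OC(=O)[C@H](C)CC)[C@H]3O[C@@]3(C)[C@@H]2CCC(C)=C[C@@H]2C1(C)C | intermediate
21 | 7β-angeloyloxy-9α,10α-epoxy-8α-[(2R)-2-methylbutanoyloxy]-4,10-secolongipin-3-en-2-one | C/C=C(/C)C(=O)O[C@@H]1[C@@H](OC(=O)[C@H](C)CC)[C@H]3O[C@@]3(C)[C@@H]2CC(=O)C(C)=C[C@@H]2C1(C)C | intermediate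
22 | 7β-angeloyloxy-9α-hydroxy-8α-[(2R)-2-methylbutanoyloxy]longipinan-2-one, C3 epimers, other centres as in 25 | C/C=C(/C)C(=O)O[C@@H]1[C@@H](OC(=O)[C@H](C)CC)[C@@H](O)[C@@]2(C)[C@@H]3CC(=O)C(C)[C@H]2[C@@H]3C1(C)C | intermediate
23 | 7β-angeloyloxy-2,9α-dihydroxy-8α-[(2R)-2-methylbutanoyloxy]longipin-2-en-1-one | C/C=C(/C)C(=O)O[C@@H]1[C@@H](OC(=O)[C@H](C)CC)[C@@H](O)[C@@]2(C)[C@@H]3C(=O)C(O)=C(C)[C@H]2[C@@H]3C1(C)C | intermediate
24 | 2-O-trifluoromethanesulfonate of 23 | C/C=C(/C)C(=O)O[C@@H]1[C@@H](OC(=O)[C@H](C)CC)[C@@H](O)[C@@]2(C)[C@@H]3C(=O)C(OS(=O)(=O)C(F)(F)F)=C(C)[C@H]2[C@@H]3C1(C)C | intermediate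
25 | (4R,5S,7S,8S,9S,10R,11R)-7-angeloyloxy-9-hydroxy-8-[(2R)-2-methylbutanoyloxy]longipin-2-en-1-one | C/C=C(/C)C(=O)O[C@@H]1[C@@H](OC(=O)[C@H](C)CC)[C@@H](O)[C@@]2(C)[C@@H]3C(=O)C=C(C)[C@H]2[C@@H]3C1(C)C | target

Total step count: 16. Longest linear sequence: 16 steps (1 → 25).

**Steps most likely to fail**

Step 13 (key step). The tertiary C10 radical may be reduced or lose a hydrogen atom to trivalent titanium (deoxygenated alkene or allylic alcohol) before the slow 4-exo closure, or the closure may revert. The fallback sets out from 21 and returns at 22. The epoxide is opened with MgI2 (Et2O–toluene, −20 °C) to the tertiary iodohydrin F1, with iodide on C10 anti to the C9 hydroxyl. The same carbon radical is then generated under a metal-free chain, (Me3Si)3SiH and Et3B/air in toluene with slow addition, so that no reducing metal competes with ring closure.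

Step 12. Hydrogen abstraction may occur at C5–H or at the C12 methyl, oxygen may be delivered to C4 of the allyl radical (transposed enone), or over-oxidation may follow. The fallback sets out from 20 and returns at 21. An ene/[2,3]-sigmatropic hydroxylation with SeO2 (cat.) and t-BuOOH in CH2Cl2, which favours the ring methylene on the more substituted alkene carbon, should give the C2 allylic alcohol F2. Dess–Martin oxidation of it then gives 21.

Step 6. Facial or endo selectivity may be poor with the bulky diene terminus, and the ether and ester donors may inhibit the catalyst. The fallback sets out from 12 and returns at 14, with an oxazolidinone auxiliary in place of the catalyst. Diene 12 reacts with N-acryloyl-(4S)-4-benzyloxazolidin-2-one and Me2AlCl (CH2Cl2, −78 °C) to the endo imide adduct F3. MeNH(OMe)·HCl with AlMe3 converts this to the Weinreb amide F4, and MeMgBr (THF, −78 → 0 °C) gives 14.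

**Further compounds**

F1 | step 13 | tertiary iodohydrin from 21: 10-iodo-9α-hydroxy-4,10-secolongipin-3-en-2-one 7-angelate 8-[(2R)-2-methylbutanoate] | C/C=C(/C)C(=O)O[C@@H]1[C@@H](OC(=O)[C@H](C)CC)[C@@H](O)[C@](C)(I)[C@@H]2CC(=O)C(C)=C[C@@H]2C1(C)C
F2 | step 12 | C2 allylic alcohol of 20 (C2 configuration open) | C/C=C(/C)C(=O)O[C@@H]1[C@@H](OC(=O)[C@H](C)CC)[C@H]3O[C@@]3(C)[C@@H]2CC(O)C(C)=C[C@@H]2C1(C)C
F3 | step 6 | endo imide adduct of 12 with N-acryloyl-(4S)-4-benzyloxazolidin-2-one | C/C=C(/C)C(=O)O[C@H]([C@@H](OCOC)C=C)C(C)(C)[C@H]1C=C(C)CC[C@H]1C(=O)N1[C@@H](Cc2ccccc2)COC1=O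
F4 | step 6 | N-methoxy-N-methyl amide corresponding to 14 | C/C=C(/C)C(=O)O[C@H]([C@@H](OCOC)C=C)C(C)(C)[C@H]1C=C(C)CC[C@H]1C(=O)N(C)OC
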